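The ratio of reagent to starting material, both as charged, is the number to read first, since target takes one reagent and over-reaction product two. The earlier runs and the flasks asked about stand as follows.

all flasks: starting material 19 mM
- south-west: reagent 18 mM; run made earlier
- north-west: reagent 35 mM; run made earlier
- zeta: reagent 30.0 mM; time 4.0 h
- theta: reagent 23.0 mM; time 4.0 h
- delta: reagent 39.0 mM; time 4.0 h

| run | time / h | target / % | starting material / % | over-reaction product / % |
|---|---|---|---|---|
| south-west | 0.333 | 2 | 97 | 0 |
| south-west | 1.00 | 67 | 21 | 12 |
| south-west | 2.00 | 66 | 19 | 12 |
| south-west | 3.00 | 70 | 20 | 15 |
| south-west | 4.00 | 67 | 18 | 14 |
| north-west | 0.333 | 68 | 18 | 16 |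
| north-west | 1.00 | 46 | 0 | 53 |
| north-west | 2.00 | 30 | 0 | 69 |
| north-west | 3.00 | 23 | 1 | 78 |
| north-west | 4.00 | 24 | 0 | 80 |

(each reading ± 1.5 percentage points)



* which of these there is most of at the end, counted by the starting material in it, zeta (over-reaction product / target / starting material)
* which of these there is most of at the end, counted by the starting material in it, theta (over-reaction product / target / starting material)
* which of these there is most of at the end, counted by the starting material in it, delta (over-reaction product / target / starting material)
* amount of the one of these that there is most of at the end, in percent of the starting material charged, zeta
* amount of the one of these that there is most of at the end, in percent of the starting material charged, theta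
* amount of the one of these that there is most of at the end, in percent of the starting material charged, delta

At the end of the south-west run, target plus twice over-reaction product comes to 95.0 % of the charge against a ratio of 94.7 %. In the north-west run it comes to 184 % against 184 %.

My own reckoning folds each recipe into the ratio less one. For theta this is 21.1 %, and this excess is what over-reaction product minus leftover starting material must equal at zero reagent. Zeta has 57.9 %, so at zero reagent and zero starting material it holds that much over-reaction product and 42.1 % target. Theta's target reaches 78.9 % less twice the starting material left, and the excess does not give that leftover. Delta's 105 % is more than the whole charge, so its reagent covers both steps for the whole of the starting material, and the amount of over-reaction product depends on time: in the north-west run it still rose from 69 % at 2.00 h to 80 % at 4.00 h. One number therefore serves zeta and not the other two.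

The forecast, holding that “the plateau means reagent exhausted, not equilibrium”, gave over-reaction product at 57 % (52 % to 62 %) for zeta, target at 64 % (60 % to 69 %) for theta, and over-reaction product at 88 % (82 % to 95 %) for delta.

The flasks give over-reaction product at 56.9 % in zeta, target at 71.1 % in theta, above the forecast's range, and over-reaction product at 91.0 % in delta.

    starting material + reagent + by-product → target + 2 by-product (k = 17.0 M⁻² s⁻¹)
    starting material + reagent → target + by-product (k = 9.20 × 10⁻⁶ M⁻¹ s⁻¹)
    reagent + target → over-reaction product (k = 0.0300 M⁻¹ s⁻¹)

Theta's reagent, the limiting reagent, stands at 0 %, with 3.95 % of starting material left against the forecast's 7. Its over-reaction product less that leftover is 21 percentage points, the excess of 21.1 %. Delta recharged with 32 mM of starting material has an excess of 21.9 %. Its reagent reaches 0 % with 0.85 % of starting material left, so the reckoning gives 22.8 % over-reaction product. That flask holds 22.7 % over-reaction product and 76.4 % target.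

(Readings and results are calculated on assumed constants.)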